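**Retrosynthetic overview**
1. (4S,5S)-Humulinone ⇒ retro-α-ketol ring expansion (five → six) to cis-4,6-dihydroxy-4,6-diprenyl-2-isovalerylcyclohexane-1,3,5-trione, which is meso.
2. That trione ⇒ two tertiary C–O disconnections (C4–OH, then C6–OH): electrophilic hydroxylation of humulone and hydroxylative dearomatisation of deoxyhumulone. These are the key bonds, and both are made in one flask.
3. Because the trione is meso, an asymmetric first hydroxylation would be erased. Absolute configuration is set by a chiral ammonium ion pair that picks one of the two enantiotopic carbinols for the contraction.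
4. Deoxyhumulone ⇒ double C-prenylation of phlorisovalerophenone ⇒ Friedel–Crafts acylation of phloroglucinol.
5. Ring order: the only carbocycle is bought as the arene, dearomatised, then contracted six → five in the last step.

Assumption: the sense of induction of the new step cannot be taken from precedent; the route is written for whichever of the two commercial pseudo-enantiomeric salts (cinchonine- or cinchonidine-derived) gives the (4S,5S) product.

Numbering: in humulone and its 4-hydroxy derivative, C1 is the ring ketone next to the carbinol C6, C2 carries the isovaleryl group, and C4 and C6 carry the prenyl groups. In the target, C1 is the ring ketone, C4 carries the acyl side chain and C5 the prenyl group.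

**Step 1**
Reactants: 1 phloroglucinol, 2 isovaleryl chloride
Product: 3 phlorisovalerophenone
Conditions: AlCl3 (3.5 equiv), CH2Cl2/PhNO2, 0 → 40 °C; ice/dilute aq HCl
Reagents that add atoms: none
Why: Friedel–Crafts acylation; the acylium–AlCl3 complex attacks the very electron-rich ring, and the first acyl group (aluminium-chelated and deactivating) stops a second acylation; no stereocentre is formed.

**Step 2**
Reactants: 3 phlorisovalerophenone, 4 prenyl bromide (2 equiv)
Product: 5 deoxyhumulone
Conditions: KOH (2 equiv), MeOH/H2O, Ar, 0 °C → rt
Reagents that add atoms: none
Why: Double SN2 C-alkylation of the ambident phloroglucinolate; in protic medium the hydrogen-bonded oxygens are shielded, so the soft allylic bromide is taken up at the two free ring carbons, and two equivalents of base and bromide limit geminal over-prenylation; no stereocentre is formed.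

**Step 3**
Reactants: 5 deoxyhumulone
Product: 8 (4S,5S)-humulinone, via humulone 6 (not isolated), via meso-4-hydroxyhumulone 7 (not isolated)
Conditions: PhC(CH3)2OOH (2.3 equiv), N-(9-anthracenylmethyl)cinchoninium or -cinchonidinium chloride (10 mol%, the pseudo-enantiomer that gives 4S,5S), K2CO3 (s, 3 equiv), toluene, Ar, dark, −10 → 0 °C, 48 h; then cold dilute aq HCl
Reagents that add atoms: cumene hydroperoxide, CC(C)(OO)c1ccccc1 (one O atom per equivalent, two equivalents used up)
Why: Proposed new method: chiral-cation-directed double C-hydroxylation with a desymmetrising α-ketol ring contraction; the toluene-soluble ammonium phenolate of 5 (an enolate of a β-triketone, known to take up electrophiles at its prenyl-bearing carbons) attacks the terminal oxygen of the hydroperoxide to give 6 (first C–O bond, dearomatisation); the more acidic 6 is re-extracted as its dienolate and is hydroxylated at C4 on the face that carries the C6–OH (anti to the C6 prenyl group, hydroperoxide hydrogen-bonded to C6–OH; second C–O bond, with the site and relative sense of the classical peroxide oxidation of humulone), so both enantiomers of 6 converge on the cis-diol 7; the tricarbonyl anion of 7 is symmetric, so 7 is meso and the configuration of 6 is irrelevant; in the contact ion pair the N+ centre and the 9-OH of the catalyst bridge the C5 carbonyl oxygen and only one of the two enantiotopic carbinol oxygens; the (S)-configured carbinol carbon C6 ionises and its C6–C1 bond shifts suprafacially to C5 in the cisoid O−/C=O geometry known from humulone → isohumulone; C6 becomes the side-chain ketone, and the old C5 becomes C4 of 8 with its OH cis to the retained C4–OH of 7 (now C5 of 8), which is (4S,5S); the prenyl C=C bonds are inert to a metal-free alkyl hydroperoxide, the potassium salts are insoluble in toluene so the unpaired background is suppressed, and precipitation of the potassium salt of 8 turns the catalyst over; closest known reaction types: asymmetric phase-transfer α-hydroxylation of β-dicarbonyl compounds with cumene hydroperoxide, the NaHCO3/cumene hydroperoxide oxidation of humulone to humulinone, and chiral-Lewis-acid-catalysed enantioselective α-ketol rearrangements.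

**Compound list**
1 | phloroglucinol (benzene-1,3,5-triol) | Oc1cc(O)cc(O)c1 | starting material
2 | isovaleryl chloride (3-methylbutanoyl chloride) | CC(C)CC(=O)Cl | starting material
3 | phlorisovalerophenone, 3-methyl-1-(2,4,6-trihydroxyphenyl)butan-1-one | CC(C)CC(=O)c1c(O)cc(O)cc1O | intermediate
4 | prenyl bromide (1-bromo-3-methylbut-2-ene) | CC(C)=CCBr | starting material
5 | deoxyhumulone, 3-methyl-1-[2,4,6-trihydroxy-3,5-bis(3-methylbut-2-enyl)phenyl]butan-1-one (achiral) | CC(C)CC(=O)c1c(O)c(CC=C(C)C)c(O)c(CC=C(C)C)c1O | intermediate
6 | humulone, 3,5,6-trihydroxy-4,6-bis(3-methylbut-2-enyl)-2-(3-methylbutanoyl)cyclohexa-2,4-dien-1-one (racemic or scalemic at C6, configuration of no consequence) | CC(C)CC(=O)C1=C(O)C(CC=C(C)C)=C(O)C(O)(CC=C(C)C)C1=O | intermediate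
7 | meso-4-hydroxyhumulone, (4R,6S)-3,4,6-trihydroxy-4,6-bis(3-methylbut-2-enyl)-2-(3-methylbutanoyl)cyclohex-2-ene-1,5-dione (both OH on one face, both prenyl groups on the other; meso through fast tricarbonyl tautomerism) | CC(C)CC(=O)C1=C(O)[C@](O)(CC=C(C)C)C(=O)[C@](O)(CC=C(C)C)C1=O | intermediate
8 | (4S,5S)-humulinone, (4S,5S)-3,4,5-trihydroxy-5-(3-methylbut-2-enyl)-2-(3-methylbutanoyl)-4-(4-methylpent-3-enoyl)cyclopent-2-en-1-one (C4–OH and C5–OH cis) | CC(C)=CCC(=O)[C@]1(O)C(O)=C(C(=O)CC(C)C)C(=O)[C@]1(O)CC=C(C)C | target

**Total step count:** 3. **Longest linear sequence:** 3.

**Steps most likely to fail**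

First, step 3 (the proposed new step). The risks are:
- low enantiomeric excess through contraction outside the chiral ion pair;
- a sluggish second hydroxylation at low temperature;
- some trans-hydroxylation, which gives the C5 epimer.

The fallback uses known chemistry, sets out from 5 and comes back at 8. O2 and Pb(OAc)2 in MeOH precipitate the lead salt of 6. Dilute H2SO4 in MeOH releases racemic 6, which is now isolated. Cumene hydroperoxide in Et2O over saturated aqueous NaHCO3 at room temperature converts it into racemic humulinone F1. One equivalent of (S)-1-phenylethylamine in EtOAc/heptane, followed by fractional crystallisation, gives the diastereomerically pure (S)-1-phenylethylammonium (4S,5S)-humulinate F2 (from crystals or mother liquor, tracked by chiral HPLC). Cold dilute aq HCl/Et2O then releases 8.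

Second, step 2. The risk is a statistical mixture of mono-, di- and geminally tri-prenylated products together with O-prenyl ethers. The fallback sets out from 3 and comes back at 5. It is an acid-mediated Friedel–Crafts prenylation with 2-methylbut-3-en-2-ol (2 equiv) and BF3·OEt2 in dioxane at room temperature. This uses the dimethylallyl cation on the neutral phenol instead of SN2 on the phenolate, so geminal dialkylation and O-alkylation drop out. It makes no new compound (F0).

Third, step 1. The risks are O-acylation, diacylation and a tedious nitrobenzene work-up. The fallback sets out from 1 and comes back at 3. A Houben–Hoesch reaction with isovaleronitrile, ZnCl2 and dry HCl in Et2O at 0 °C precipitates 3-methyl-1-(2,4,6-trihydroxyphenyl)butan-1-iminium chloride F3, which is boiled in water to give 3.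

**Further compounds**
F1 | step 3 | racemic humulinone (1:1 mixture of 8 and its enantiomer, C4–OH and C5–OH cis) | CC(C)=CCC(=O)[C@]1(O)C(O)=C(C(=O)CC(C)C)C(=O)[C@]1(O)CC=C(C)C.CC(C)=CCC(=O)[C@@]1(O)C(O)=C(C(=O)CC(C)C)C(=O)[C@@]1(O)CC=C(C)C
F2 | step 3 | (S)-1-phenylethylammonium (4S,5S)-humulinate | CC(C)=CCC(=O)[C@]1(O)C([O-])=C(C(=O)CC(C)C)C(=O)[C@]1(O)CC=C(C)C.C[C@H]([NH3+])c1ccccc1
F0 | step 2 | none | none
F3 | step 1 | 3-methyl-1-(2,4,6-trihydroxyphenyl)butan-1-iminium chloride | CC(C)CC(=[NH2+])c1c(O)cc(O)cc1O.[Cl-]
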